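The indole is cut at C3–C3a, the bond that joins the benzene ring to the pyrrole carbon β to N1. In the precursor, ethyl (Z)-3-[(4,5-dibromo-2-iodophenyl)amino]acrylate, that carbon is the nucleophilic β-carbon of an N-aryl enamine (the acrylate α-carbon), and the future C3a carries iodine ortho to nitrogen. One palladium-catalysed operation closes the pyrrole ring at the iodine-marked carbon only, which fixes the 5,6-dibromo pattern and leaves both C–Br bonds intact. The C3 ester, which makes the enamine stable and easy to prepare, then serves as a traceless handle: saponification and ipso-bromodecarboxylation with NBS put the third bromine at C3.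

Key step: step 3

Remark on the chemistry: the target is planar and has no stereocentre, so no enantiomer has to be selected. The only stereo-element on the way, the Z geometry of the enamine precursor, is consumed in the ring closure.

Step 1
Reactants: 1 3,4-dibromoaniline
Product: 2 4,5-dibromo-2-iodoaniline
Conditions: NIS (1.05 equiv), AcOH, rt, dark
Reagents that add atoms: N-iodosuccinimide, O=C1CCC(=O)N1I
Why: Electrophilic aromatic iodination directed by the amino group; the para position is blocked by bromine and, of the two ortho positions, the one flanked by NH2 and Br is hindered, so iodine should enter at the open ortho carbon.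

Step 2
Reactants: 2 4,5-dibromo-2-iodoaniline; 3 ethyl propiolate
Product: 4 ethyl (Z)-3-[(4,5-dibromo-2-iodophenyl)amino]acrylate
Conditions: 3 (1.5 equiv), EtOH, reflux
Reagents that add atoms: none
Why: Aza-Michael addition (conjugate hydroamination) of the aniline nitrogen to the terminal alkyne carbon gives the β-aminoacrylate, whose Z isomer should be favoured at equilibrium by the intramolecular N–H···O=C hydrogen bond; any E isomer is carried along, since both lead to the same indole.

Step 3
Reactants: 4 ethyl (Z)-3-[(4,5-dibromo-2-iodophenyl)amino]acrylate
Product: 6 ethyl 5,6-dibromo-1H-indole-3-carboxylate, via ethyl 5,6-dibromo-3H-indole-3-carboxylate 5 (not isolated)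
Conditions: Pd(OAc)2 (5 mol%), n-Bu4NCl (1 equiv), NaHCO3 (2.5 equiv), DMF, 80 °C, N2
Reagents that add atoms: none
Why: Pd(0) formed in situ inserts into the C–I bond, the arylpalladium(II) is captured by the enamine β-carbon (the acrylate α-carbon) with loss of the N–H proton to bicarbonate, and reductive elimination from the resulting six-membered palladacycle forges C3–C3a to give 3H-indole 5, which tautomerises to the aromatic 1H-indole 6. The closest known reaction type is the palladium-catalysed intramolecular Heck-type cyclisation of N-(2-halophenyl) enaminones and β-aminoacrylates to 3-acylindoles and indole-3-carboxylates. The pyrrole ring closes in a formally 5-endo-trig mode, which is feasible because the bond forms by reductive elimination from the palladacycle and not by direct carbopalladation. No stereocentre persists: C3 of 5 is only transiently sp3 and is planarised on tautomerisation, and the enamine geometry is irrelevant because E and Z forms interconvert through the imine tautomer. The step needs site selectivity, secured by the iodine sitting ortho to nitrogen on the carbon that becomes C3a, and chemoselectivity for C–I over the two C–Br bonds, secured by the much faster oxidative addition into C–I under phosphine-free conditions at moderate temperature.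

Step 4
Reactants: 6 ethyl 5,6-dibromo-1H-indole-3-carboxylate
Product: 8 5,6-dibromo-1H-indole-3-carboxylic acid, via sodium 5,6-dibromo-1H-indole-3-carboxylate 7 (not isolated)
Conditions: NaOH (4 equiv), EtOH/H2O, reflux; then 1 M HCl, 0 °C, to pH 3
Reagents that add atoms: sodium hydroxide, [Na+].[OH-]
Why: Saponification (base-mediated acyl substitution) of the vinylogous carbamate needs hot aqueous hydroxide, which the aryl bromides tolerate, and cold acidification should release the acid without acid-promoted protodecarboxylation.

Step 5
Reactants: 8 5,6-dibromo-1H-indole-3-carboxylic acid
Product: 9 3,5,6-tribromo-1H-indole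
Conditions: NBS (1.0 equiv), DMF, 0 °C to rt, dark
Reagents that add atoms: N-bromosuccinimide, O=C1CCC(=O)N1Br
Why: Electrophilic ipso-bromodecarboxylation (halodecarboxylation of an electron-rich heteroaromatic acid): electrophilic bromine attacks C3, the most nucleophilic indole position, and the σ-adduct rearomatises by losing CO2 in place of a proton, so one equivalent of NBS should put bromine exactly where the carboxyl group was.

Compound list
1 | 3,4-dibromoaniline | Nc1ccc(Br)c(Br)c1 | starting material
2 | 4,5-dibromo-2-iodoaniline | Nc1cc(Br)c(Br)cc1I | intermediate
3 | ethyl propiolate | CCOC(=O)C#C | starting material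
4 | ethyl (Z)-3-[(4,5-dibromo-2-iodophenyl)amino]acrylate | CCOC(=O)/C=C\Nc1cc(Br)c(Br)cc1I | intermediate
5 | ethyl 5,6-dibromo-3H-indole-3-carboxylate (racemic, transient tautomer) | CCOC(=O)C1C=Nc2cc(Br)c(Br)cc12 | intermediate
6 | ethyl 5,6-dibromo-1H-indole-3-carboxylate | CCOC(=O)c1c[nH]c2cc(Br)c(Br)cc12 | intermediate
7 | sodium 5,6-dibromo-1H-indole-3-carboxylate | [Na+].[O-]C(=O)c1c[nH]c2cc(Br)c(Br)cc12 | intermediate
8 | 5,6-dibromo-1H-indole-3-carboxylic acid | OC(=O)c1c[nH]c2cc(Br)c(Br)cc12 | intermediate
9 | 3,5,6-tribromo-1H-indole | Brc1cc2[nH]cc(Br)c2cc1Br | target

Total step count: 5. Longest linear sequence: 5 steps (1 to 9).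

Steps most likely to fail

Step 3. Oxidative addition into a C–Br bond could compete with insertion into C–I, or protodeiodination could outrun the slow 5-endo closure, giving oligomers or a reduced open-chain enamine. The fallback sets out from 1 and 3 and does without the iodine. Aza-Michael addition in refluxing ethanol should give ethyl (Z)-3-[(3,4-dibromophenyl)amino]acrylate F1. A palladium(II)-catalysed cross-dehydrogenative cyclisation (Pd(OAc)2 cat., Cu(OAc)2 as oxidant, K2CO3, DMF, 80–100 °C) would then close C3–C3a by palladation of the less hindered ortho C–H bond, and the route is rejoined at 6. No C–I bond is involved and palladium(0) is reoxidised as it forms. The price is that the closure site is set by sterics alone, so any 4,5-dibromo isomer would have to be removed by crystallisation.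

Step 5. A second bromination at C2 or oxidative degradation of the electron-rich ring could compete with loss of CO2, and the free N–H 3-bromoindole may suffer on acidic work-up. The fallback sets out from 8 and separates the two events. Protodecarboxylation (cat. Ag2CO3, AcOH, DMSO, 120 °C) should give 5,6-dibromo-1H-indole F2. Electrophilic bromination at C3 with pyridinium tribromide (1.0 equiv) in pyridine at 0 °C would then give the target, and the route is rejoined at 9.

Step 2. The conjugate addition may stall because the aniline is deactivated by three halogens and hindered by the ortho iodine, and the propiolate may oligomerise on prolonged heating. The fallback sets out from 2 and replaces the alkyne hydroamination by an acid-promoted enamine exchange with commercial ethyl (E)-3-(dimethylamino)acrylate (AcOH, rt to 50 °C). The protonated enaminoester takes up the aniline and expels dimethylamine, giving the same β-aminoacrylate directly. No new compound arises (F0), and the route is rejoined at 4.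

Further compounds
F1 | step 3 | ethyl (Z)-3-[(3,4-dibromophenyl)amino]acrylate | CCOC(=O)/C=C\Nc1ccc(Br)c(Br)c1
F2 | step 5 | 5,6-dibromo-1H-indole | Brc1cc2cc[nH]c2cc1Br
F0 | step 2 | none | none
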